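## Structural features

The target is a (2S)-flavan: ring A (benzo) is fused to ring C (dihydropyran), C2 carries the unsubstituted phenyl ring B, and C8 of ring A is joined through a biaryl bond to C2' of a benzofuran made of ring D (furan) and ring E (benzo). Ring A is substituted all round, with OMe on C5, a free OH on C7, the benzofuranyl carbon on C8 and the pyran oxygen O1 on C8a. Ring E repeats a 2-methylphloroglucinol pattern in which the three oxygens play three different roles around the C5' methyl group: O1' in the furan, OMe on C4' and a free OH on C6'. C2 is the only stereocentre and has no stereogenic neighbour; the C8–C2' axis is flanked on the benzofuran side only by O1' and C3'–H, so it is not expected to be a stable stereogenic axis. The fragile points are the benzylic aryl ether bond C2–O1 (ionisation by strong acid, hydrogenolysis), the electron-rich 2-arylbenzofuran (acid, electrophiles, oxidants) and the two phenols, which should stay masked until the end. The real difficulty is regiochemical: C6 and C8 of ring A both lie between two oxygens, O4' and O6' of ring E are equally alike, and the C8–C2' bond has to be made between two ortho oxygens. The key step uses the fact that O1 on C8a and the carbon substituent on C8 are neighbours, with C8 next to the C7 oxygen: a C8–C8a aryne can take O1 at C8a from the tethered C2 alkoxide and leave a carbanion on C8, which iodine marks as the coupling site.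

## Logic of the disconnections

24 is traced back to 22 by cutting the O–Si bond on O6' and the O–CH2 acetal bond on O7. Both phenols stay masked through the coupling; the skeleton is not simplified. The demand is an unmasking that spares C2–O1 and the benzofuran: fluoride first, then dilute methanolic acid, in one flask by way of 23.

22 is cut at the biaryl bond C8–C2' into 11 and 21. This is the only bond joining the two halves, so the cut is fully convergent and each half holds one ring system. The forward coupling must work at an iodide flanked by two oxygens, with a boronate that can lose boron to protonation.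

11 is cut at O1–C8a and C8–I to give 7 (key step). One operation closes ring C and tells C8 from C6; 7 is an open-chain carbinol with one stereocentre and a fluorine as the only extra atom. The forward step needs deprotonation at C8–H only, ring closure ahead of any intermolecular capture of the aryne, and a C8 anion that lasts until iodine is added.

7 is traced to 6 by removing the C2–H bond (ketone reduction). The stereocentre then comes from a prochiral aryl alkyl ketone under reagent control; the demand is good discrimination between phenyl and the CH2CH2Ar chain.

6 goes back through 5 to 3 and 4 by cutting C3–C4, formed as a C=C bond by aldol condensation and then saturated. This leaves two simple carbonyl compounds. The hydrogenation must stop at the ketone and spare the C–F bond.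

3 goes back through 2 to 1 by cutting the aryl C–OMe bond (the future C5–O) and the O–CH2 acetal bond. The two fluorines of 1 and 2 are equivalent by symmetry, so substitution by methoxide raises no regiochemical question; formylation of a 3,5-disubstituted phenol would leave the site open to doubt. The demand is to stop after one substitution.

21 goes back through 20 to 19 by cutting C2'–B and O4'–CH3. C2'–H is the most reactive C–H bond of 20, and O4' is the only free oxygen of 19, so neither step needs a selectivity that the substrate does not already provide.

19 is cut at C7'–C7a', C6'–C7', C4'–C5' and C4'–C3a' into 13 and 16. The connectivity of the annulation places OH on C4', methyl on C5' and the silyl ether on C6' with no choice, so O4' and O6' are differentiated when ring E forms. The demand is that the ketene 17 is trapped by 16 faster than it dimerises and that furan C3 accepts the final ring closure.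

13 comes from 12 by cutting the bond between the carbonyl carbon and the diazo carbon, and 16 from 14 by cutting the ynol C–O and O–Si bonds. All of 1, 4, 12 and 14 are purchasable.

## Other disconnections considered

Alternative 1: Ring D would be cut at C3'–C3a' and O1'–C2'. In the forward step the 8-acetylflavan A2 and the O-arylhydroxylamine A3 condense under acid to an O-aryl oxime. Its ene-hydroxylamine tautomer undergoes a [3,3] shift that forms C3'–C3a', and the freed phenol closes O1'–C2' with expulsion of the nitrogen to give A1.
- In its favour: ring D is made without any cross-coupling at the hindered C8, which is better than the chosen plan on that point. Both partners are simple and the reagent is only acid.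
- Against it: the shift in A3 can reach either carbon ortho to the N–O oxygen, one next to OMe (wanted) and one next to the silyl ether. Only the bulk of the silyl group would bias this, whereas the chosen plan fixes the ring E pattern by connectivity in step 9. Hot acid acts on a molecule that already holds C2–O1. The benzyl ether on O7 would come off by hydrogenolysis, which threatens C2–O1 and the C2'=C3' bond.
- Comparison: A2 needs an acyl group on C8, so the C6/C8 question remains and would again call for a C8 anion such as 10; the two plans are equal in that need. Step economy is about equal, with one more deprotection operation.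

Alternative 2: Ring C would be cut at C3–C4 and O1–C2. A confined chiral Brønsted acid would dehydrate the hydroxymethyl phenol A5 to the ortho-quinone methide A7, which adds styrene A6 across C4 and O1 in a hetero-Diels–Alder reaction to give A4.
- In its favour: ring C, two bonds and the C2 stereocentre are formed in one catalytic step from an achiral phenol and a commodity alkene. This replaces steps 3 to 6 of the chosen plan and is clearly better on step economy for ring C. The regiochemistry of addition (oxygen to the benzylic carbon) is as secure as in the chosen plan.
- Against it: the whole hindered biaryl, with three different oxygen substituents on ring A, must exist before ring C (in A5), so the C8 problem moves to an earlier and less tractable compound. The catalyst must control the face of addition next to a bulky ortho aryl group, and C3' of the electron-rich benzofuran can itself attack A7. Two benzyl ethers would again be removed by hydrogenolysis next to C2–O1.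
- Comparison: stereocontrol here rests on a demanding catalyst–substrate match, whereas the chosen plan uses a ketone reduction whose sense follows from the aryl/alkyl size difference. If the catalytic step were selective, the alternative would be the shorter route.

Alternative 3: Ring E would be cut at C7'–C7a', C4'–C5', C6'–C7' and C4'–C3a'. Irradiation of the furyl diazoketone A9 with 16 and then heating would give the benzofuran-4-ol A8 through a Wolff rearrangement, a [2+2] addition, a 4π ring opening and a 6π closure.
- In its favour: the ring E pattern is fixed by mechanism and O4' is left as the only free oxygen. On this the alternative is the exact equal of the chosen plan, which runs the same annulation on the simple furan 13 in step 9. The smaller 2-furyl partner may also couple to C8 more easily than a benzofuranyl one, a point in its favour.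
- Against it: A9 still needs a C8–heteroaryl bond at the same hindered position, so 11 and the key step are not avoided. Acylation, diazo formation, photolysis and methylation would all be carried out late on the most valuable intermediate and all lie in the longest linear sequence.
- Comparison: the number of operations is about the same, but the chosen plan is more convergent and keeps diazo and photochemistry on a cheap fragment.

Key step: step 6

Remark on the chemistry (assumption): rotation about the C8–C2' bond is taken as fast at room temperature, so C2 is the only stereogenic element to control.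

## Route

Step 1
Reactants: 1 2,6-difluoro-4-hydroxybenzaldehyde
Product: 2 2,6-difluoro-4-(methoxymethoxy)benzaldehyde
Conditions: MOMCl, i-Pr2NEt, CH2Cl2, 0 °C → rt
Reagents that add atoms: chloromethyl methyl ether, COCCl
Why: O-alkylation of the acidic para-formyl phenol (acetal protection) should be clean, since the phenol is the only nucleophilic site and the acetal withstands every basic and reducing step that follows.

Step 2
Reactants: 2 2,6-difluoro-4-(methoxymethoxy)benzaldehyde
Product: 3 2-fluoro-6-methoxy-4-(methoxymethoxy)benzaldehyde
Conditions: NaOMe (1.05 equiv), MeOH, 50 °C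
Reagents that add atoms: sodium methoxide, C[O-].[Na+]
Why: Nucleophilic aromatic substitution of a fluorine ortho to the formyl group through a Meisenheimer adduct; the two fluorines are equivalent, so one regioisomer should form, and the new methoxy group lowers the reactivity of the second fluorine enough for one equivalent to stop at 3.

Step 3
Reactants: 3 2-fluoro-6-methoxy-4-(methoxymethoxy)benzaldehyde; 4 acetophenone
Product: 5 (E)-3-[2-fluoro-6-methoxy-4-(methoxymethoxy)phenyl]-1-phenylprop-2-en-1-one
Conditions: KOH, EtOH, 0 °C → rt
Reagents that add atoms: none
Why: Claisen–Schmidt condensation of a non-enolisable aldehyde with the enolate of 4, followed by E1cB dehydration, should give the E-enone; at this temperature the remaining fluorine, now flanked by a donor, is not expected to be displaced.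

Step 4
Reactants: 5 (E)-3-[2-fluoro-6-methoxy-4-(methoxymethoxy)phenyl]-1-phenylprop-2-en-1-one
Product: 6 3-[2-fluoro-6-methoxy-4-(methoxymethoxy)phenyl]-1-phenylpropan-1-one
Conditions: H2 (1 atm), Pd/C, Ph2S (cat.), EtOAc, rt
Reagents that add atoms: none
Why: Heterogeneous hydrogenation of the conjugated C=C bond; the sulfide-moderated catalyst should leave the aryl ketone, the C–F bond and the acetal untouched.

Step 5
Reactants: 6 3-[2-fluoro-6-methoxy-4-(methoxymethoxy)phenyl]-1-phenylpropan-1-one
Product: 7 (S)-3-[2-fluoro-6-methoxy-4-(methoxymethoxy)phenyl]-1-phenylpropan-1-ol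
Conditions: (R)-2-methyl-CBS-oxazaborolidine (10 mol %), BH3·SMe2, THF, −20 °C; MeOH quench
Reagents that add atoms: none
Why: Corey–Bakshi–Shibata reduction: the ketone binds the (R)-oxazaborolidine–borane complex with phenyl as the large group away from the catalyst, and hydride is delivered to the Re face, which should set the (S) configuration at the future C2.

Step 6
Reactants: 7 (S)-3-[2-fluoro-6-methoxy-4-(methoxymethoxy)phenyl]-1-phenylpropan-1-ol
Product: 11 (S)-8-iodo-5-methoxy-7-(methoxymethoxy)flavan, via C8-lithiated fluoroarene alkoxide 8 (not isolated), via C8–C8a aryne alkoxide 9 (not isolated), via 8-lithioflavan 10 (not isolated)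
Conditions: lithium 2,2,6,6-tetramethylpiperidide (2.5 equiv, from the amine and n-BuLi), THF (dilute), −78 → −20 °C; then I2, −78 °C → rt
Reagents that add atoms: iodine, [I][I]
Why: The first equivalent of the hindered amide forms the lithium alkoxide and the second removes C8–H, the most acidic ring proton because it lies between fluorine and the methoxymethoxy oxygen, to give 8; on warming, 8 should lose LiF, and since C4a carries the side chain the only aryne that can form is the C8–C8a aryne 9. The tethered alkoxide then adds to C8a in a 6-exo-dig closure of ring C (the attacked carbon lies in the new ring, its aryne partner C8 outside it); the closest known reaction type is the intramolecular addition of alkoxides to arynes generated from haloarenes by ortho-lithiation, with electrophilic quench of the resulting aryllithium. Both the three-carbon tether and the inductive pull of the C7 oxygen direct the nucleophile to C8a, so the carbanion appears on C8 in 10, where chelation by the methoxymethoxy group stabilises it. Iodine then caps C8, which settles the C8 against C6 question without any electrophilic substitution. No stereocentre is formed, and C2 keeps its configuration because the C2–O bond is never broken. The step needs site-selective deprotonation (secured by the fluorine), capture of the aryne by the tether ahead of addition of the base (secured by the bulk of the tetramethylpiperidide and by dilution) and survival of the C8 anion until the quench (secured by low temperature and the excess of base).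

Step 7
Reactants: 12 furan-2-carbonyl chloride
Product: 13 2-diazo-1-(furan-2-yl)ethan-1-one
Conditions: Me3SiCHN2 (2 equiv), THF/MeCN, 0 °C → rt
Reagents that add atoms: (trimethylsilyl)diazomethane, C[Si](C)(C)C=[N+]=[N-]
Why: Acylation of the diazoalkane carbon by the acid chloride (the first stage of an Arndt–Eistert sequence) followed by loss of the silyl group to chloride should give the diazoketone without the use of diazomethane.

Step 8
Reactants: 14 1-propynyllithium
Product: 16 triisopropyl(prop-1-yn-1-yloxy)silane, via lithium prop-1-yn-1-olate 15 (not isolated)
Conditions: t-BuOOLi (from t-BuOOH and LiN(SiMe3)2), THF, −78 → 0 °C; then i-Pr3SiOTf, −78 °C → rt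
Reagents that add atoms: lithium tert-butyl peroxide, CC(C)(C)OO[Li]; triisopropylsilyl trifluoromethanesulfonate, CC(C)[Si](OS(=O)(=O)C(F)(F)F)(C(C)C)C(C)C
Why: Electrophilic oxygen transfer from the lithium peroxide to the alkynyllithium gives the ynolate 15, and the bulky silyl triflate should silylate it on oxygen to give the siloxyalkyne.

Step 9
Reactants: 13 2-diazo-1-(furan-2-yl)ethan-1-one; 16 triisopropyl(prop-1-yn-1-yloxy)silane
Product: 19 5-methyl-6-(triisopropylsilyloxy)-1-benzofuran-4-ol, via furan-2-ylketene 17 (not isolated), via furyl siloxycyclobutenone 18 (not isolated)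
Conditions: hν (254 nm), ClCH2CH2Cl, rt; then 80 °C
Reagents that add atoms: none
Why: Danheiser benzannulation: photochemical Wolff rearrangement gives ketene 17, whose carbonyl carbon bonds to the nucleophilic methyl-bearing carbon of 16 in a [2+2] addition to give 18; thermal 4π ring opening, 6π closure onto furan C3 and tautomerisation should then give the phenol. The connectivity places OH on C4, methyl on C5 and the silyl ether on C6 without any regiochemical choice.

Step 10
Reactants: 19 5-methyl-6-(triisopropylsilyloxy)-1-benzofuran-4-ol
Product: 20 4-methoxy-5-methyl-6-(triisopropylsilyloxy)-1-benzofuran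
Conditions: MeI, K2CO3, acetone, reflux
Reagents that add atoms: iodomethane, IC
Why: Williamson methylation of the only free phenol; the aryl triisopropylsilyl ether should survive carbonate in an aprotic solvent.

Step 11
Reactants: 20 4-methoxy-5-methyl-6-(triisopropylsilyloxy)-1-benzofuran
Product: 21 2-[4-methoxy-5-methyl-6-(triisopropylsilyloxy)-1-benzofuran-2-yl]-4,4,5,5-tetramethyl-1,3,2-dioxaborolane
Conditions: [Ir(OMe)(cod)]2 (1.5 mol %), 4,4'-di-tert-butyl-2,2'-bipyridine (3 mol %), B2pin2 (1.0 equiv), THF, 50 °C
Reagents that add atoms: bis(pinacolato)diboron, CC1(C)OB(OC1(C)C)B1OC(C)(C)C(C)(C)O1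
Why: Iridium-catalysed C–H borylation of benzofurans occurs at C2, the C–H bond next to the ring oxygen; C7 is shielded by O1 and the bulky silyl ether and C3 by the peri methoxy group, so one boronate is expected.

Step 12
Reactants: 11 (S)-8-iodo-5-methoxy-7-(methoxymethoxy)flavan; 21 2-[4-methoxy-5-methyl-6-(triisopropylsilyloxy)-1-benzofuran-2-yl]-4,4,5,5-tetramethyl-1,3,2-dioxaborolane
Product: 22 (S)-5-methoxy-7-(methoxymethoxy)-8-[4-methoxy-5-methyl-6-(triisopropylsilyloxy)-1-benzofuran-2-yl]flavan
Conditions: Pd(OAc)2 (5 mol %), SPhos (10 mol %), K3PO4, toluene/H2O, 80 °C
Reagents that add atoms: none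
Why: Suzuki–Miyaura coupling; the bulky electron-rich biarylphosphine on zerovalent palladium should allow oxidative addition and reductive elimination at the iodide flanked by two oxygens and make transmetalation faster than loss of boron from 21, and the mild base leaves C2 and both protecting groups alone.

Step 13
Reactants: 22 (S)-5-methoxy-7-(methoxymethoxy)-8-[4-methoxy-5-methyl-6-(triisopropylsilyloxy)-1-benzofuran-2-yl]flavan
Product: 24 (S)-8-(6-hydroxy-4-methoxy-5-methyl-1-benzofuran-2-yl)-5-methoxyflavan-7-ol, via C6' phenol methoxymethyl ether 23 (not isolated)
Conditions: Bu4NF, THF, 0 °C; then HCl (2 M), MeOH, 40 °C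
Reagents that add atoms: none
Why: Fluoride cleaves the aryl O–Si bond to give 23, and acid-catalysed acetal exchange with methanol then removes the methoxymethyl group; the acid is kept dilute and warm, not hot, so that the benzylic C2–O1 bond (no cation-stabilising group on ring B) and the benzofuran should survive.

## Compound list

1 | 2,6-difluoro-4-hydroxybenzaldehyde | O=Cc1c(F)cc(O)cc1F | starting material
2 | 2,6-difluoro-4-(methoxymethoxy)benzaldehyde | O=Cc1c(F)cc(OCOC)cc1F | intermediate
3 | 2-fluoro-6-methoxy-4-(methoxymethoxy)benzaldehyde | COc1cc(OCOC)cc(F)c1C=O | intermediate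
4 | acetophenone | CC(=O)c1ccccc1 | starting material
5 | (E)-3-[2-fluoro-6-methoxy-4-(methoxymethoxy)phenyl]-1-phenylprop-2-en-1-one | COc1cc(OCOC)cc(F)c1/C=C/C(=O)c1ccccc1 | intermediate
6 | 3-[2-fluoro-6-methoxy-4-(methoxymethoxy)phenyl]-1-phenylpropan-1-one | COc1cc(OCOC)cc(F)c1CCC(=O)c1ccccc1 | intermediate
7 | (S)-3-[2-fluoro-6-methoxy-4-(methoxymethoxy)phenyl]-1-phenylpropan-1-ol | COc1cc(OCOC)cc(F)c1CC[C@@H](c1ccccc1)O | intermediate
8 | lithium (S)-3-[2-fluoro-3-lithio-6-methoxy-4-(methoxymethoxy)phenyl]-1-phenylpropan-1-olate | COc1cc(OCOC)c([Li])c(F)c1CC[C@@H](c1ccccc1)O[Li] | intermediate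
9 | lithium (S)-3-[2,3-didehydro-6-methoxy-4-(methoxymethoxy)phenyl]-1-phenylpropan-1-olate (C8–C8a aryne) | COC1=C(CC[C@@H](c2ccccc2)O[Li])C#CC(OCOC)=C1 | intermediate
10 | (S)-8-lithio-5-methoxy-7-(methoxymethoxy)flavan | COc1cc(OCOC)c([Li])c2c1CC[C@@H](c1ccccc1)O2 | intermediate
11 | (S)-8-iodo-5-methoxy-7-(methoxymethoxy)flavan | COc1cc(OCOC)c(I)c2c1CC[C@@H](c1ccccc1)O2 | intermediate
12 | furan-2-carbonyl chloride | O=C(Cl)c1ccco1 | starting material
13 | 2-diazo-1-(furan-2-yl)ethan-1-one | O=C(C=[N+]=[N-])c1ccco1 | intermediate
14 | 1-propynyllithium | CC#C[Li] | starting material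
15 | lithium prop-1-yn-1-olate | CC#CO[Li] | intermediate
16 | triisopropyl(prop-1-yn-1-yloxy)silane | CC#CO[Si](C(C)C)(C(C)C)C(C)C | intermediate
17 | 2-(furan-2-yl)ethen-1-one (furan-2-ylketene) | O=C=Cc1ccco1 | intermediate
18 | 4-(furan-2-yl)-2-methyl-3-(triisopropylsilyloxy)cyclobut-2-en-1-one (racemic) | O=C1C(C)=C(O[Si](C(C)C)(C(C)C)C(C)C)C1c1ccco1 | intermediate
19 | 5-methyl-6-(triisopropylsilyloxy)-1-benzofuran-4-ol | Cc1c(O)c2ccoc2cc1O[Si](C(C)C)(C(C)C)C(C)C | intermediate
20 | 4-methoxy-5-methyl-6-(triisopropylsilyloxy)-1-benzofuran | COc1c(C)c(O[Si](C(C)C)(C(C)C)C(C)C)cc2occc12 | intermediate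
21 | 2-[4-methoxy-5-methyl-6-(triisopropylsilyloxy)-1-benzofuran-2-yl]-4,4,5,5-tetramethyl-1,3,2-dioxaborolane | COc1c(C)c(O[Si](C(C)C)(C(C)C)C(C)C)cc2oc(B3OC(C)(C)C(C)(C)O3)cc12 | intermediate
22 | (S)-5-methoxy-7-(methoxymethoxy)-8-[4-methoxy-5-methyl-6-(triisopropylsilyloxy)-1-benzofuran-2-yl]flavan | COc1cc(OCOC)c(-c2cc3c(OC)c(C)c(O[Si](C(C)C)(C(C)C)C(C)C)cc3o2)c2c1CC[C@@H](c1ccccc1)O2 | intermediate
23 | (S)-4-methoxy-2-[5-methoxy-7-(methoxymethoxy)flavan-8-yl]-5-methyl-1-benzofuran-6-ol | COc1cc(OCOC)c(-c2cc3c(OC)c(C)c(O)cc3o2)c2c1CC[C@@H](c1ccccc1)O2 | intermediate
24 | (S)-8-(6-hydroxy-4-methoxy-5-methyl-1-benzofuran-2-yl)-5-methoxyflavan-7-ol | COc1cc(O)c(-c2cc3c(OC)c(C)c(O)cc3o2)c2c1CC[C@@H](c1ccccc1)O2 | target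

## Step count and least certain steps

Total step count: 13. Longest linear sequence: 8 steps (steps 1 to 6, 12 and 13).

Step 6 (key step). The most likely failure is intermolecular capture of the aryne, by the amide base or by a second aryllithium, before the alkoxide closes the ring; the second is protonation of the C8 anion by the liberated amine before iodine arrives. Both would come from the aryne and the anion living too long at the temperature needed for LiF loss. The fallback separates iodination from ring closure and avoids the aryne. It sets out from 7: deprotonation with the same base is held at −78 °C, where 8 keeps its fluorine, and iodine is added at that temperature to give (S)-3-[2-fluoro-3-iodo-6-methoxy-4-(methoxymethoxy)phenyl]-1-phenylpropan-1-ol F1. The potassium alkoxide of F1 (KN(SiMe3)2, THF/DMPU, 60 °C) is then closed onto the fluorine-bearing carbon by intramolecular nucleophilic aromatic substitution, helped by the ortho iodine and the two meta alkoxy groups. The sequence comes back to the route at 11.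

Step 9. The most likely failure is dimerisation of the ketene, or photodegradation of the furan chromophore, outrunning the [2+2] addition, since the ketene is formed slowly under light in the presence of an absorbing product. The fallback makes the same ketene without light or a diazo compound. It sets out from 16: 2-(furan-2-yl)acetyl chloride F2, made from purchased furan-2-ylacetic acid and (COCl)2, is added slowly with Et3N to 16 in toluene, so that 17 forms by dehydrochlorination and is trapped at once to give 18. Compound 18 is then isolated and heated at 80–110 °C, and the fallback comes back to the route at 19.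

Step 12. The most likely failure is loss of boron from the electron-rich benzofuran-2-yl boronate by protonation in the aqueous base before it can transmetalate to the crowded arylpalladium iodide. The fallback replaces boron by zinc under anhydrous conditions (Negishi coupling). It sets out from 20, which is deprotonated at C2 with n-BuLi (THF, −78 °C; C7 is blocked by the silyl ether) to give 2-lithio-4-methoxy-5-methyl-6-(triisopropylsilyloxy)-1-benzofuran F3. F3 is transmetalated with ZnCl2 to [4-methoxy-5-methyl-6-(triisopropylsilyloxy)-1-benzofuran-2-yl]zinc chloride F4, which is coupled with 11 using Pd2(dba)3 and SPhos in THF at 50 °C. The fallback comes back to the route at 22.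

Step 13. The most likely failure is acid damage while the acetal is cleaved: protonation of the electron-rich benzofuran at C3', or ionisation of the benzylic C2–O1 bond with loss of configuration, made worse by fluoride salts carried into the acid stage. The fallback moves the acid treatment to a point before the benzofuran is attached and leaves only fluoride for the end. It sets out from 11, which is treated with HCl in MeOH to give (S)-8-iodo-5-methoxyflavan-7-ol F5. F5 is coupled as the free phenol with 21 under the conditions of step 12 to give (S)-5-methoxy-8-[4-methoxy-5-methyl-6-(triisopropylsilyloxy)-1-benzofuran-2-yl]flavan-7-ol F6, and Bu4NF then removes the silyl group. The fallback comes back to the route at 24.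

## Further compounds

F1 | step 6 | (S)-3-[2-fluoro-3-iodo-6-methoxy-4-(methoxymethoxy)phenyl]-1-phenylpropan-1-ol | COc1cc(OCOC)c(I)c(F)c1CC[C@@H](c1ccccc1)O
F2 | step 9 | 2-(furan-2-yl)acetyl chloride | O=C(Cl)Cc1ccco1
F3 | step 12 | 2-lithio-4-methoxy-5-methyl-6-(triisopropylsilyloxy)-1-benzofuran | COc1c(C)c(O[Si](C(C)C)(C(C)C)C(C)C)cc2oc([Li])cc12
F4 | step 12 | [4-methoxy-5-methyl-6-(triisopropylsilyloxy)-1-benzofuran-2-yl]zinc chloride | COc1c(C)c(O[Si](C(C)C)(C(C)C)C(C)C)cc2oc([Zn]Cl)cc12
F5 | step 13 | (S)-8-iodo-5-methoxyflavan-7-ol | COc1cc(O)c(I)c2c1CC[C@@H](c1ccccc1)O2
F6 | step 13 | (S)-5-methoxy-8-[4-methoxy-5-methyl-6-(triisopropylsilyloxy)-1-benzofuran-2-yl]flavan-7-ol | COc1cc(O)c(-c2cc3c(OC)c(C)c(O[Si](C(C)C)(C(C)C)C(C)C)cc3o2)c2c1CC[C@@H](c1ccccc1)O2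
A1 | alternative 1 | (S)-7-benzyloxy-5-methoxy-8-[4-methoxy-5-methyl-6-(triisopropylsilyloxy)-1-benzofuran-2-yl]flavan | COc1cc(OCc2ccccc2)c(-c2cc3c(OC)c(C)c(O[Si](C(C)C)(C(C)C)C(C)C)cc3o2)c2c1CC[C@@H](c1ccccc1)O2
A2 | alternative 1 | (S)-8-acetyl-7-benzyloxy-5-methoxyflavan | COc1cc(OCc2ccccc2)c(C(C)=O)c2c1CC[C@@H](c1ccccc1)O2
A3 | alternative 1 | O-[3-methoxy-4-methyl-5-(triisopropylsilyloxy)phenyl]hydroxylamine | NOc1cc(OC)c(C)c(O[Si](C(C)C)(C(C)C)C(C)C)c1
A4 | alternative 2 | (S)-7-benzyloxy-8-(6-benzyloxy-4-methoxy-5-methyl-1-benzofuran-2-yl)-5-methoxyflavan | COc1cc(OCc2ccccc2)c(-c2cc3c(OC)c(C)c(OCc4ccccc4)cc3o2)c2c1CC[C@@H](c1ccccc1)O2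
A5 | alternative 2 | 3-benzyloxy-2-(6-benzyloxy-4-methoxy-5-methyl-1-benzofuran-2-yl)-6-(hydroxymethyl)-5-methoxyphenol | COc1cc(OCc2ccccc2)c(-c2cc3c(OC)c(C)c(OCc4ccccc4)cc3o2)c(O)c1CO
A6 | alternative 2 | styrene | C=Cc1ccccc1
A7 | alternative 2 | 3-benzyloxy-2-(6-benzyloxy-4-methoxy-5-methyl-1-benzofuran-2-yl)-5-methoxy-6-methylidenecyclohexa-2,4-dien-1-one | COC1=CC(OCc2ccccc2)=C(-c2cc3c(OC)c(C)c(OCc4ccccc4)cc3o2)C(=O)C1=C
A8 | alternative 3 | (S)-2-[5-methoxy-7-(methoxymethoxy)flavan-8-yl]-5-methyl-6-(triisopropylsilyloxy)-1-benzofuran-4-ol | COc1cc(OCOC)c(-c2cc3c(O)c(C)c(O[Si](C(C)C)(C(C)C)C(C)C)cc3o2)c2c1CC[C@@H](c1ccccc1)O2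
A9 | alternative 3 | (S)-2-diazo-1-{5-[5-methoxy-7-(methoxymethoxy)flavan-8-yl]furan-2-yl}ethan-1-one | COc1cc(OCOC)c(-c2ccc(C(=O)C=[N+]=[N-])o2)c2c1CC[C@@H](c1ccccc1)O2
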